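The numbers in the tables were computed from invented constants.

However long a flask runs, the forms of its catalyst add up to what was charged, so the number worth carrying is how much product that stock buys before it is lost.

1. product, in percent of the starting material first charged, at 4.0 d
2. the option that brings most further product ("none" if no option brings more than 2 percentage points) (alder / ash / cedar / elm / maple / none)
3. product present, with what was taken out counted in, in percent of the starting material first charged, after elm
4. product present, with what was taken out counted in, in percent of the starting material first charged, after maple

| setting | north-east | north | flask |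
|---|---|---|---|
| starting material | 0.010 M | 0.0067 M | 0.010 M |
| partner | 5 mM | 5 mM | 5.00 mM |
| free catalyst | 5 µM | 5 µM | 5.0 µM |
| temperature | −20 °C | −20 °C | −20 °C |
| remark | the very flask that is asked about, followed so far | run made earlier |  |
| time |  |  | 4.0 d |

- north-east (time / h: product / %): 25.0: 11.8; 50.0: 16.4; 72.0: 17.4; 96.0: 18.4
- north (time / h: product / %): 1.00: 1.4; 2.50: 2.7; 6.00: 6.9; 15.0: 12.5

(readings scatter by 0.5 percentage points)

- alder: at 4.0 d take out 90 % of the product then present, then wait 30 h
- ash: at 4.0 d add free catalyst, 100 % of the amount charged, then wait 30 h
- cedar: at 4.0 d raise the temperature by 15 K, then wait 30 h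
- elm: change nothing and wait 30 h more
- maple: at 4.0 d add partner, 100 % of the amount charged, then wait 30 h

- removed product is counted in
- what was read earlier has a scatter of 0.5 percentage points, one standard deviation
- the earlier runs do not show what temperature does; that part of a forecast is a guess
- additions bring no volume worth counting

Read in concentration, both runs lie roughly on one curve, and the north-east run flattens near 1.84 mM of product with 3.16 mM of partner still present, so I assume that catalyst is being lost, with a lifetime read from the first and last north-east readings as 24.4 h. You can solve two extreme versions of this flask in your head. In the first, each catalyst gives a fixed turnover number, 368, whatever the partner does. In the second, loss competes with capture of partner, so turnovers per catalyst lost follow [partner], and the logarithm of charged over remaining [partner], times charged [partner] over charged catalyst, gives 459, the partner budget, meaning the turnovers one catalyst would give if [partner] stayed at its charge. A partner order between zero and one puts the real flask between them, so a second charge of catalyst, ash, should add between 8.2 percentage points and 13 points in 30 h. The rest is a correction to the large plateau, because at that lifetime my estimate of the catalyst still working at 4.0 d is a share of about 1.96 %. I therefore keep 18.4 % for now, and I reckon that waiting adds about 0.26 points and that maple, scaling that remnant by the rise in [partner], adds about 0.67 points, which is less than 2 points; cedar is a guess I do not price.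

The forecast gave 18.4 %, 19 % after elm, 19.5 % after maple and ash as best, on the ground that if the catalyst has died “fresh catalyst restarts the reaction”, with about 13 points for ash, the top of my range.

The flask gives 17.9 %, 18.3 % after elm and 18.7 % after maple, and ash is best, adding 8.6 points, which is more than my lower version and less than my upper one.

    starting material + free catalyst → catalyst intermediate A (k = 29000 M⁻¹ h⁻¹, Ea = 46.0 kJ mol⁻¹)
    catalyst intermediate A ⇌ catalyst intermediate B (K = 1.00, k = 1100 h⁻¹, Ea = 55.0 kJ mol⁻¹, ΔH = 19.0 kJ mol⁻¹)
    partner + catalyst intermediate B ⇌ catalyst intermediate C (K = 30.0 M⁻¹, k = 3.80 × 10⁶ M⁻¹ h⁻¹, Ea = 37.0 kJ mol⁻¹, ΔH = −28.0 kJ mol⁻¹)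
    catalyst intermediate C → free catalyst + product (k = 240 h⁻¹, Ea = 59.0 kJ mol⁻¹)
    catalyst intermediate B → spent catalyst (k = 0.0780 h⁻¹, Ea = 77.0 kJ mol⁻¹)
    (constants at −20 °C)

Now take the neighbouring flask charged with 8.5 × 10⁻⁶ M of free catalyst. The fixed turnover number gives it 31.3 %, while the budget, with the whole of that charge counted as lost, gives 27.1 %. That neighbouring flask holds 96.7 % spent catalyst, 46.9 % of its partner and 26.6 % of product at 96.0 h.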